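The isoflavone is cut at its C4 carbonyl, a single carbon lying between C4a of ring A and C3, the ring C carbon that carries ring B; this carbon is supplied by carbon monoxide. In one operation a palladium catalyst joins an ortho-oxygenated aryl iodide (ring A, both phenols masked as methoxymethyl acetals), CO and a β-methoxystyrene (ring B plus C3 and C2) to an open 3-methoxy-2-aryl enone, forming the C4a–C4 and C4–C3 bonds. Because both phenol protecting groups are the same acetal, one acid treatment then frees them and closes ring C by loss of methanol at C2.

Key step: step 4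

Remark: the Wittig reaction delivers the enol ether as a mixture of E and Z isomers; it is carried on as such, and neither it nor the enone derived from it is given an alkene descriptor, because this geometry disappears when ring C closes.

Step 1
Reactants: 1 2-methoxybenzene-1,4-diol (methoxyhydroquinone)
Product: 2 2-methoxy-1,4-bis(methoxymethoxy)benzene
Conditions: MOMCl (2.6 equiv), iPr2NEt (3.5 equiv), CH2Cl2, 0 °C to rt, N2
Reagents that add atoms: chloromethyl methyl ether (MOMCl), COCCl
Why: Williamson-type O-alkylation of both phenols by the reactive α-chloro ether under a hindered amine base should give the bis-acetal cleanly, and the amine base avoids the air-sensitive hydroquinone dianion.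

Step 2
Reactants: 2 2-methoxy-1,4-bis(methoxymethoxy)benzene
Product: 3 1-iodo-4-methoxy-2,5-bis(methoxymethoxy)benzene
Conditions: NIS (1.05 equiv), MeCN, rt, dark
Reagents that add atoms: N-iodosuccinimide (NIS), O=C1CCC(=O)N1I
Why: Electrophilic aromatic iodination of this 1,2,4-trioxygenated ring should occur para to the methoxy group and ortho to one acetal oxygen, since the site between two oxygens is hindered and the third site has only one ortho oxygen, and NIS without added acid should leave the methoxymethyl acetals intact.

Step 3
Reactants: 4 2,4,5-trimethoxybenzaldehyde; 5 (methoxymethyl)triphenylphosphonium chloride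
Product: 7 1,2,4-trimethoxy-5-(2-methoxyethenyl)benzene (E/Z mixture), via methoxymethylenetriphenylphosphorane 6 (not isolated)
Conditions: 5, KOtBu, THF, 0 °C; then 4, 0 °C to rt
Reagents that add atoms: none
Why: Wittig olefination of the aldehyde by the alkoxymethylene ylide generated with KOtBu should give the enol ether as an E/Z mixture that is used as such, with base-washed silica in the purification to prevent hydrolysis.

Step 4
Reactants: 3 1-iodo-4-methoxy-2,5-bis(methoxymethoxy)benzene; 7 1,2,4-trimethoxy-5-(2-methoxyethenyl)benzene (E/Z mixture); 8 carbon monoxide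
Product: 9 3-methoxy-1-[4-methoxy-2,5-bis(methoxymethoxy)phenyl]-2-(2,4,5-trimethoxyphenyl)prop-2-en-1-one (mixture of alkene isomers)
Conditions: 7 (2 equiv), Pd(OAc)2 (5 mol%), 1,3-bis(diphenylphosphino)propane (6 mol%), Et3N (2 equiv), CO (10 bar), 1,4-dioxane, 100 °C
Reagents that add atoms: none
Why: Proposed new method: Pd(OAc)2 is reduced in the flask to zerovalent palladium, which inserts into the C–I bond of 3; CO then inserts to give an aroylpalladium iodide, enol ether 7 inserts into the Pd–acyl bond with the acyl carbon bonding to the ring B-bearing carbon and palladium to the methoxy-bearing carbon, and bond rotation followed by syn β-hydride elimination (HI taken up by Et3N) releases 9. The closest known reaction type is the carbonylative Heck coupling of aryl halides or triflates with terminal vinyl ethers to 3-alkoxy-1-arylpropenones; what is new is a 1,2-disubstituted, β-aryl enol ether as the alkene partner. No ring is closed and no stereocenter is formed, and both geometric isomers of 7 carry the hydrogen needed for the elimination. Two selectivities are required: the acyl group must bond to the aryl-bearing and not the oxygen-bearing alkene carbon, which the polarisation of the enol ether by its methoxy oxygen should secure (the same carbon is the one protonated in enol ether hydrolysis), and carbonylation must outrun direct arylation, which CO pressure and the fast CO insertion into an electron-rich arylpalladium bond should secure. Both phenols are masked as acetals, so the acylpalladium species cannot be trapped as an aryl ester.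

Step 5
Reactants: 9 3-methoxy-1-[4-methoxy-2,5-bis(methoxymethoxy)phenyl]-2-(2,4,5-trimethoxyphenyl)prop-2-en-1-one
Product: 11 6-hydroxy-7-methoxy-3-(2,4,5-trimethoxyphenyl)-4H-chromen-4-one (target), via bis-phenol enone 10 (not isolated)
Conditions: HCl (3 M in MeOH), 60 °C, N2
Reagents that add atoms: none
Why: Acid-catalysed acetal exchange with methanol should remove both methoxymethyl groups, after which the phenol ortho to the ketone adds to C2 of the protonated vinylogous ester and methanol is eliminated (6-endo-trig oxa-Michael addition–elimination), forming the O1–C2 bond of ring C and leaving the C6 hydroxyl free.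

Compound list
1 | 2-methoxybenzene-1,4-diol (methoxyhydroquinone) | COc1cc(O)ccc1O | starting material
2 | 2-methoxy-1,4-bis(methoxymethoxy)benzene | COCOc1ccc(OCOC)c(OC)c1 | intermediate
3 | 1-iodo-4-methoxy-2,5-bis(methoxymethoxy)benzene | COCOc1cc(OC)c(OCOC)cc1I | intermediate
4 | 2,4,5-trimethoxybenzaldehyde | COc1cc(OC)c(C=O)cc1OC | starting material
5 | (methoxymethyl)triphenylphosphonium chloride | COC[P+](c1ccccc1)(c1ccccc1)c1ccccc1.[Cl-] | starting material
6 | methoxymethylenetriphenylphosphorane | COC=P(c1ccccc1)(c1ccccc1)c1ccccc1 | intermediate (not isolated)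
7 | 1,2,4-trimethoxy-5-(2-methoxyethenyl)benzene, E/Z mixture | COC=Cc1cc(OC)c(OC)cc1OC | intermediate
8 | carbon monoxide | [C-]#[O+] | starting material
9 | 3-methoxy-1-[4-methoxy-2,5-bis(methoxymethoxy)phenyl]-2-(2,4,5-trimethoxyphenyl)prop-2-en-1-one, mixture of alkene isomers | COC=C(C(=O)c1cc(OCOC)c(OC)cc1OCOC)c1cc(OC)c(OC)cc1OC | intermediate
10 | 1-(2,5-dihydroxy-4-methoxyphenyl)-3-methoxy-2-(2,4,5-trimethoxyphenyl)prop-2-en-1-one, mixture of alkene isomers | COC=C(C(=O)c1cc(O)c(OC)cc1O)c1cc(OC)c(OC)cc1OC | intermediate (not isolated)
11 | 6-hydroxy-7-methoxy-3-(2,4,5-trimethoxyphenyl)-4H-chromen-4-one | COc1cc2occ(-c3cc(OC)c(OC)cc3OC)c(=O)c2cc1O | target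

Total step count: 5.
Longest linear sequence: 4 steps (steps 1, 2, 4 and 5, from methoxyhydroquinone); step 3 is the one-step ring B branch.

Steps most likely to fail

Step 4 (new method). The hindered internal enol ether may insert slowly into the acylpalladium bond, or with the acyl group delivered to the oxygen-bearing carbon. Direct arylation without CO uptake, or consumption of the aroylpalladium species by traces of water, could also drain the iodide. The fallback is the classical deoxybenzoin route, which sets out from 3 and returns at 11.
- Commercial 2-(2,4,5-trimethoxyphenyl)acetic acid (COc1cc(OC)c(CC(=O)O)cc1OC) is converted with 1,1'-carbonyldiimidazole and MeNHOMe·HCl in CH2Cl2 into N-methoxy-N-methyl-2-(2,4,5-trimethoxyphenyl)acetamide F1.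
- Iodine–magnesium exchange on 3 (iPrMgCl·LiCl, THF, −20 °C) should give [4-methoxy-2,5-bis(methoxymethoxy)phenyl]magnesium chloride F2.
- F2 acylates F1 to give the deoxybenzoin 1-[4-methoxy-2,5-bis(methoxymethoxy)phenyl]-2-(2,4,5-trimethoxyphenyl)ethan-1-one F3.
- Condensation with N,N-dimethylformamide dimethyl acetal (toluene, 100 °C) should give the enaminone 3-(dimethylamino)-1-[4-methoxy-2,5-bis(methoxymethoxy)phenyl]-2-(2,4,5-trimethoxyphenyl)prop-2-en-1-one F4.
- Under the conditions of step 5 both acetals should be lost to give 1-(2,5-dihydroxy-4-methoxyphenyl)-3-(dimethylamino)-2-(2,4,5-trimethoxyphenyl)prop-2-en-1-one F5, which closes ring C with loss of dimethylamine to give 11.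

Step 2. Without acid activation the iodination may stall, and forcing it risks cleavage of a methoxymethyl acetal or a second iodination. The fallback sets out from 2 and returns at 3. Bromination with NBS (MeCN, 0 °C), which needs no acid and should take the same para-to-methoxy position, would give 1-bromo-4-methoxy-2,5-bis(methoxymethoxy)benzene F6. Bromine–lithium exchange (n-BuLi, THF, −78 °C) would give [4-methoxy-2,5-bis(methoxymethoxy)phenyl]lithium F7, and an I2 quench would give 3, so the C–I bond is made by iodinolysis of an aryllithium and not by electrophilic substitution.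

Step 5. Ring closure may remain incomplete, or the transient hydroquinone-type bis-phenol may be oxidised by air in hot protic acid. The fallback sets out from 9 and returns at 10. Deprotection and cyclisation are separated: ZnBr2 and n-PrSH in CH2Cl2 at 0 °C should cleave both acetals within minutes without protic acid to give 10, which is isolated cold. Catalytic p-toluenesulfonic acid in degassed toluene at 80 °C should then close ring C to give 11. No new compound is needed.

Further compounds
F1 | step 4 | N-methoxy-N-methyl-2-(2,4,5-trimethoxyphenyl)acetamide | CON(C)C(=O)Cc1cc(OC)c(OC)cc1OC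
F2 | step 4 | [4-methoxy-2,5-bis(methoxymethoxy)phenyl]magnesium chloride | COCOc1cc(OC)c(OCOC)cc1[Mg]Cl
F3 | step 4 | 1-[4-methoxy-2,5-bis(methoxymethoxy)phenyl]-2-(2,4,5-trimethoxyphenyl)ethan-1-one | COCOc1cc(OC)c(OCOC)cc1C(=O)Cc1cc(OC)c(OC)cc1OC
F4 | step 4 | 3-(dimethylamino)-1-[4-methoxy-2,5-bis(methoxymethoxy)phenyl]-2-(2,4,5-trimethoxyphenyl)prop-2-en-1-one (alkene geometry not controlled) | CN(C)C=C(C(=O)c1cc(OCOC)c(OC)cc1OCOC)c1cc(OC)c(OC)cc1OC
F5 | step 4 | 1-(2,5-dihydroxy-4-methoxyphenyl)-3-(dimethylamino)-2-(2,4,5-trimethoxyphenyl)prop-2-en-1-one (alkene geometry not controlled) | CN(C)C=C(C(=O)c1cc(O)c(OC)cc1O)c1cc(OC)c(OC)cc1OC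
F6 | step 2 | 1-bromo-4-methoxy-2,5-bis(methoxymethoxy)benzene | COCOc1cc(OC)c(OCOC)cc1Br
F7 | step 2 | [4-methoxy-2,5-bis(methoxymethoxy)phenyl]lithium | [Li]c1cc(OCOC)c(OC)cc1OCOC
F0 | step 5 | none | none
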